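All constants were set for the occasion; no experiment stands behind them.

Slowness is what I hand over at this bench: reagent as charged catches the catalyst intermediate at 701 min⁻¹ per intermediate, while that intermediate falls back to free catalyst and open intermediate at 9800 min⁻¹, far faster.

starting material 1.0 M; reagent 1.20 equiv; free catalyst 0.071 mol%

    reagent + catalyst intermediate → free catalyst + product (k1 = 9.73 M⁻¹ s⁻¹)
    free catalyst + open intermediate ⇌ catalyst intermediate (K2 = 0.43 M⁻¹, k2 = 70.2 M⁻¹ s⁻¹)
    starting material ⇌ dormant form (K3 = 9.7, k3 = 0.0115 s⁻¹)
    starting material + free catalyst → free catalyst + open intermediate (k4 = 63.7 M⁻¹ s⁻¹)

- apparent order in reagent when 5.0% of the starting material are converted (percent change of the rate of making product for one percent more reagent charged)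

When you come early in the run, expect open intermediate to gather ahead of product. With starting material as charged, free catalyst turns it into open intermediate at 3820 min⁻¹ per free catalyst, faster than capture makes product per catalyst intermediate, and a part of the starting material slips into the dormant form. Don't add reagent to hurry the starting material: neither step that uses it has reagent on its left-hand side.

My reckoning rests on the capture share, the part of the catalyst intermediate's losses that goes to reagent, which is capture over capture plus return, 6.67%. With the open intermediate held as it is, the catalyst intermediate's level goes with one over its total loss, and the rate of making product is reagent times that level. So one percent more reagent gives one percent more rate, less the capture share, and I commit to an order of 0.933. This is a pre-equilibrium, trimmed by that share.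

The forecast also gives 0.93, holding that “the rate is nearly first order in reagent”.

The simulation gives 0.93.

At 2.00 min this flask has reagent at 85.7% of its charge, so the capture share goes from 6.67% as charged to 5.77%. The binding constant times the open intermediate, 61.5% of the starting material charged, less that share, gives catalyst intermediate over free catalyst as 0.249, and this flask holds 20.0% against 80.0% of the catalyst charged. In a second flask with twice the reagent, the capture share as charged comes to 12.5%, and the time to 5.0% conversion changes by a factor of 1.00.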